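## The problem

Target 19 is a 1,7-diarylheptanoid folded into an oxane. The ring is numbered here O1, C2 (2-(4-hydroxy-3-methoxyphenyl)ethyl arm), C3, C4 (free hydroxyl), C5, C6 (4-hydroxy-3,5-dimethoxyphenyl ring). The three stereocentres are C2 (S), C4 (R) and C6 (S); all substituents are cis and equatorial, so the target is the thermodynamically preferred ring isomer. In open-chain terms the C2 oxygen and the C6 oxygen are each 1,3-anti to the C4 hydroxyl. C6 is benzylic to a ring with a para oxygen, so its C–O bond ionises easily. It cannot be trusted as a fixed centre through acid, but it can be set last under equilibrium. C4 cannot be corrected later, and because it sits 1,3 to both C2 and C6 it is the centre from which the others can be relayed. The two phenols are electron-rich and oxidisable; they must be masked through carbanion, Lewis-acid and hydride chemistry and released without cleaving the benzylic C6–O1 bond. β-Hydroxy ketone intermediates are prone to dehydration. What makes a short assembly possible is that C3–C4–C5 is the three-carbon skeleton of epichlorohydrin with its oxygen on the middle carbon, while C2 and C6 each carry exactly one oxygen. Both can therefore be introduced at the carbonyl oxidation level as acyl-anion equivalents that attack the two electrophilic ends of that C3 unit.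

## Retrosynthesis

**19 ⇒ 18.** The two phenolic O–CH2Ph bonds are cut (benzyl groups added). Benzyl ethers are preferred to silyl or acetal groups because they tolerate t-BuLi, the BF3/thiol step, AcOH and aqueous MeI, and they leave under neutral conditions. The forward reaction must remove two aryl benzyl ethers from 18 without hydrogenolysing the ring C6–O1 bond.

**18 ⇒ 17.** The O1–C6 bond is cut, opening the oxane to the acyclic 1,3,5-triol 17. Cutting O1–C2 instead would require an SN2 closure at an unactivated secondary carbon with a pre-set leaving group of defined configuration. C6 can be closed by ionisation, and the closure is reversible, so the configuration of C6 in 17 does not matter. The precursor loses the ring and one stereocentre that needs control. The forward reaction must ionise only at C6, close the six-membered ring through the C2 hydroxyl and equilibrate to the all-equatorial isomer.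

**17 ⇒ 16.** The C–H bonds at C2 and C6 are removed, giving β-hydroxy diketone 16. The C4 hydroxyl lies 1,3 to both carbonyls and can deliver hydride to each. Three stereocentres collapse to one. The forward reduction must give the 1,3-anti relationship at C2; the outcome at C6 is free.

**16 ⇒ 15.** Both carbonyls are masked as 1,3-dithianes, giving bis-dithiane carbinol 15. This is a functional-group change only. The forward hydrolysis must not oxidise or halogenate the alkoxyarenes or dehydrate the product.

**15 ⇒ 6 + 10 + 9.** The C2–C3 and C5–C6 bonds are cut. The pieces are the arylethyl dithiane 6, the aryl dithiane 9 and (R)-epichlorohydrin 10. Aldol cuts at the same bonds with normal polarity would need two different aldol events and would have to create C4 by induction. Here both nucleophiles are of one type, both bonds form in one flask and C4 is bought. The precursors are achiral and hold one arene each. The forward reaction must open the epoxide of 10 before chloride is displaced. It must also add the arylethyl anion first, because with the R enantiomer this order gives R at the carbinol.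

**6 ⇒ 4 + 5, then 4 ⇒ 3 ⇒ 2 ⇒ 1.** The two C–S bonds of 6 are cut to aldehyde 4 and propane-1,3-dithiol 5. Aldehyde 4 goes back through alcohol 3 and benzyl ether 2 to eugenol 1, which already contains the arene and the three-carbon chain. Alkylating a lithiated dithiane with a 2-arylethyl halide was set aside because such halides eliminate to styrenes.

**9 ⇒ 8 + 5, then 8 ⇒ 7.** The C–S bonds of 9 are cut to benzylated aldehyde 8 and dithiol 5; 8 comes from syringaldehyde 7 by O-benzylation.

## Roads not taken

**Alternative 1:** The ring is opened at O1–C2 with a shift of the unsaturation, back to the open-chain benzylic allylic alcohol A2. In A2, C4 (as silyl ether) and C6 (free carbinol) are already in place. In the forward direction catalytic FeCl3·6H2O would ionise the doubly activated alcohol. The C6 hydroxyl would add to the far end of the delocalised cation, and reversible closure would settle on the all-cis styrenyl oxane A1.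
- Merits: the closure is catalytic, releases only water, and gives 2,6-cis by equilibration. One hydrogenation would later saturate the styrene and remove the benzyl group.
- Weak points: A2 needs C4 and C6 installed by two separate stereo-defining operations. Its C6 carbinol is benzylic on an oxygenated ring and would ionise in competition unless that ring is deactivated. This forces a pivalate on the syringyl oxygen, and so three kinds of protecting group and two extra removals.
- Comparison: the ring closure is cleaner than step 10 and avoids stoichiometric organolithiums, HMPA and thiols. The chosen plan sets against this a single purchased stereocentre, a shorter path to the cyclisation substrate, and the use of the lability of C6 instead of its suppression.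

**Alternative 2:** Three bonds (C5–C6, C2–C3, O1–C2) are cut at once. The components are the bis(trimethylsilyl) dienol ether of methyl acetoacetate A4 and the aldehydes 8 and 4. In one flask, A4 would add to 8 under Ti(OiPr)4 and BINOL and set C6. Aldehyde 4 would then condense at C3, and the benzylic hydroxyl would close the ring by oxa-Michael addition to give A3. Ester removal, ketone reduction from the axial face and hydrogenolysis would follow.
- Merits: this is the shortest road, about three operations fewer than the chosen plan, and more convergent. It uses the same two aldehydes.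
- Weak points: the absolute configuration of the whole molecule would rest on a catalyst-controlled addition to an electron-rich, poorly electrophilic aldehyde. The carbinol so formed is the ionisable benzylic C6, and it must survive the acidic condensation and closure. The enolisable aldehyde 4 can also self-condense.
- Comparison: Alternative 2 wins on step count. The chosen plan buys its configuration, places the stereochemical origin at the non-ionisable C4, and sets C6 last under thermodynamic control.

**Alternative 3:** The C2–C3 bond is cut as the result of an oxygen-to-carbon rearrangement. The precursor is the cis enol acetal A6, built from aldehyde 4 and a β-hydroxy acid obtained by asymmetric acetate aldol addition to 8. Me2AlCl would cleave the acetal, and the resulting oxocarbenium and enolate halves would recombine at carbon (Petasis–Ferrier rearrangement) to give ketone A5, the decarboxylated counterpart of A3.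
- Merits: the 2,6-cis relationship is fixed kinetically in a chair-like recombination and does not depend on equilibration. A cyclic ketone is simpler to reduce than a double directed reduction is to run.
- Weak points: A6 requires an auxiliary or catalyst for the aldol step, then hydrolysis, acetalisation and a stoichiometric titanium methylenation. The C6–O bond of A6 is benzylic on an electron-rich ring and is a second site for Lewis-acid cleavage, which would scramble the only centre carrying absolute information. The step count is no lower than that of the chosen plan.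
- Comparison: Alternative 3 is better in the kinetic security of ring formation. The chosen plan offers a purchased stereocentre that is never at risk, cheaper reagents and identical operations on both arms.

Key step: step 7

Remark on the chemistry: commercial (R)-epichlorohydrin of high enantiomeric purity is assumed; the enantiomeric purity of the route rests on it.

## Route

Step 1
Reactants: 1 eugenol (4-allyl-2-methoxyphenol)
Product: 2 4-allyl-1-(benzyloxy)-2-methoxybenzene
Conditions: BnBr, K2CO3, DMF, rt
Reagents that add atoms: benzyl bromide, BrCc1ccccc1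
Why: Williamson etherification of the phenoxide; the benzyl ether should withstand the organolithium, Lewis-acid and hydride steps and leave in the final hydrogenolysis.

Step 2
Reactants: 2 4-allyl-1-(benzyloxy)-2-methoxybenzene
Product: 3 3-[4-(benzyloxy)-3-methoxyphenyl]propan-1-ol
Conditions: 9-BBN, THF, 0 °C to rt; then NaOH, H2O2, 0 °C to rt
Reagents that add atoms: hydrogen peroxide, OO
Why: Hydroboration–oxidation; the bulky dialkylborane places boron on the terminal carbon of the allyl group, so the primary alcohol should be the only regioisomer of consequence.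

Step 3
Reactants: 3 3-[4-(benzyloxy)-3-methoxyphenyl]propan-1-ol
Product: 4 3-[4-(benzyloxy)-3-methoxyphenyl]propanal
Conditions: TEMPO (cat.), PhI(OAc)2, CH2Cl2, rt
Reagents that add atoms: none
Why: Oxoammonium-mediated (TEMPO) oxidation stops at the aldehyde and leaves the alkoxyarene and the benzyl ether alone; the aldehyde is used without storage.

Step 4
Reactants: 4 3-[4-(benzyloxy)-3-methoxyphenyl]propanal; 5 propane-1,3-dithiol
Product: 6 2-{2-[4-(benzyloxy)-3-methoxyphenyl]ethyl}-1,3-dithiane
Conditions: BF3·OEt2 (cat.), CH2Cl2, 0 °C to rt
Reagents that add atoms: none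
Why: Lewis-acid-catalysed dithioacetalisation, the masking half of Corey–Seebach umpolung; a catalytic amount of BF3·OEt2 at 0 °C stays short of the conditions under which thiols cleave aryl benzyl ethers.

Step 5
Reactants: 7 syringaldehyde (4-hydroxy-3,5-dimethoxybenzaldehyde)
Product: 8 4-(benzyloxy)-3,5-dimethoxybenzaldehyde
Conditions: BnBr, K2CO3, DMF, 60 °C
Reagents that add atoms: benzyl bromide, BrCc1ccccc1
Why: Williamson etherification; the phenol is flanked by two methoxy groups but is acidified by the para formyl group, so O-alkylation should go to completion on warming.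

Step 6
Reactants: 8 4-(benzyloxy)-3,5-dimethoxybenzaldehyde; 5 propane-1,3-dithiol
Product: 9 2-[4-(benzyloxy)-3,5-dimethoxyphenyl]-1,3-dithiane
Conditions: BF3·OEt2 (cat.), CH2Cl2, 0 °C to rt
Reagents that add atoms: none
Why: Lewis-acid-catalysed dithioacetalisation of an aromatic aldehyde; as in step 4 the catalytic, cold conditions should spare the benzyl ether.

Step 7
Reactants: 6 2-{2-[4-(benzyloxy)-3-methoxyphenyl]ethyl}-1,3-dithiane; 10 (R)-epichlorohydrin; 9 2-[4-(benzyloxy)-3,5-dimethoxyphenyl]-1,3-dithiane
Product: 15 (2R)-1-{2-[4-(benzyloxy)-3,5-dimethoxyphenyl]-1,3-dithian-2-yl}-3-(2-{2-[4-(benzyloxy)-3-methoxyphenyl]ethyl}-1,3-dithian-2-yl)propan-2-ol, via 2-lithio-2-(arylethyl)dithiane 11 (not isolated), via chlorohydrin lithium alkoxide 12 (not isolated), via transposed (R)-epoxide 13 (not isolated), via 2-lithio-2-aryldithiane 14 (not isolated)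
Conditions: 6, t-BuLi, THF/HMPA (10:1), −78 °C; 10 (slight excess), −78 to 0 °C; then 14 (from 9, n-BuLi, THF, −78 to −20 °C), −78 °C to rt; aq. NH4Cl
Reagents that add atoms: none
Why: Lithiated dithiane 11 opens 10 at its unsubstituted epoxide carbon to give chlorohydrin alkoxide 12; on warming 12 expels chloride to form the transposed epoxide 13, and the separately made benzylic anion 14 opens 13 at its terminal carbon, so the C2–C3 and C5–C6 bonds of the later ring form in one flask. The closest known reaction type is the one-flask linchpin coupling of two different 2-lithio-1,3-dithianes with epichlorohydrin, an extension of Corey–Seebach umpolung. No ring of the target is closed; the only ring formed is the transient oxirane of 13, by 3-exo-tet displacement of chloride, and it is consumed again. No stereocentre is created: the carbinol carbon of 15 is the stereocentre of 10, none of whose four bonds is broken, and with the arylethyl anion added first to the R enantiomer it emerges as R, the configuration of C4. The step needs regioselectivity in the first addition, because direct displacement of chloride would lead to the enantiomer of 13; the strained epoxide carbon is far more reactive than the primary chloride towards the carbanion at −78 °C. It also needs the two anions kept apart: addition of 11 is complete at −78 °C while closure of 12 to 13 sets in only on warming, so 11 is spent before 13 exists and the symmetrical double adduct should not form. Both openings occur at CH2 termini because the tertiary dithianyl carbanions are too bulky for the substituted carbon.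

Step 8
Reactants: 15 bis-dithiane carbinol
Product: 16 (3R)-1-[4-(benzyloxy)-3,5-dimethoxyphenyl]-7-[4-(benzyloxy)-3-methoxyphenyl]-3-hydroxyheptane-1,5-dione
Conditions: MeI, CaCO3, MeCN/H2O (9:1), 45 °C
Reagents that add atoms: water, O
Why: Alkylative dithiane hydrolysis: S-methylation makes each sulfur a leaving group and water captures the thionium ion; MeI neither oxidises nor halogenates the alkoxyarenes, and CaCO3 keeps the medium neutral so the β-hydroxy diketone should not dehydrate.

Step 9
Reactants: 16 β-hydroxy diketone
Product: 17 (1S,3R,5S)-1-[4-(benzyloxy)-3,5-dimethoxyphenyl]-7-[4-(benzyloxy)-3-methoxyphenyl]heptane-1,3,5-triol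
Conditions: Me4NBH(OAc)3, MeCN/AcOH (1:1), −30 °C to rt
Reagents that add atoms: none
Why: Evans–Saksena reduction: the C4 hydroxyl exchanges with an acetate on boron and the bound hydride is delivered intramolecularly through a chair-like transition state to each flanking ketone in turn, giving the 1,3-anti carbinol on both sides. The centre that matters is C2 of the later ring (C5 of 17, S); the benzylic centre (C1 of 17) is also formed anti but is reset in step 10.

Step 10
Reactants: 17 anti,anti-triol
Product: 18 (2S,4R,6S)-2-[4-(benzyloxy)-3,5-dimethoxyphenyl]-6-{2-[4-(benzyloxy)-3-methoxyphenyl]ethyl}oxan-4-ol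
Conditions: p-TsOH·H2O (cat.), CH2Cl2, 0 °C to rt
Reagents that add atoms: none
Why: Acid-catalysed dehydrative etherification of SN1 type: only the benzylic carbinol, stabilised by the para benzyloxy group, ionises, and the C2 hydroxyl captures the cation to close the six-membered ring (the C4 hydroxyl could only form an oxetane). Reversible ionisation of the product lets the mixture settle on the all-equatorial isomer, which fixes the aryl-bearing carbon as S whichever epimer of 17 enters; C2 and C4 are untouched.

Step 11
Reactants: 18 bis-benzyl ether of the target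
Product: 19 (2S,4R,6S)-2-(4-hydroxy-3,5-dimethoxyphenyl)-6-[2-(4-hydroxy-3-methoxyphenyl)ethyl]oxan-4-ol
Conditions: H2 (1 atm), 10% Pd/C, EtOAc, rt
Reagents that add atoms: none
Why: Catalytic hydrogenolysis; aryl benzyl ethers are cleaved on palladium much faster than the dialkyl-type benzylic ring C–O bond under neutral conditions in an aprotic solvent, so both phenols should be freed with the oxane intact.

## Compound list

1 | eugenol (4-allyl-2-methoxyphenol) | C=CCc1ccc(O)c(OC)c1 | starting material
2 | 4-allyl-1-(benzyloxy)-2-methoxybenzene | C=CCc1ccc(OCc2ccccc2)c(OC)c1 | intermediate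
3 | 3-[4-(benzyloxy)-3-methoxyphenyl]propan-1-ol | OCCCc1ccc(OCc2ccccc2)c(OC)c1 | intermediate
4 | 3-[4-(benzyloxy)-3-methoxyphenyl]propanal | O=CCCc1ccc(OCc2ccccc2)c(OC)c1 | intermediate
5 | propane-1,3-dithiol | SCCCS | starting material
6 | 2-{2-[4-(benzyloxy)-3-methoxyphenyl]ethyl}-1,3-dithiane | COc1cc(CCC2SCCCS2)ccc1OCc1ccccc1 | intermediate
7 | syringaldehyde (4-hydroxy-3,5-dimethoxybenzaldehyde) | COc1cc(C=O)cc(OC)c1O | starting material
8 | 4-(benzyloxy)-3,5-dimethoxybenzaldehyde | COc1cc(C=O)cc(OC)c1OCc1ccccc1 | intermediate
9 | 2-[4-(benzyloxy)-3,5-dimethoxyphenyl]-1,3-dithiane | COc1cc(C2SCCCS2)cc(OC)c1OCc1ccccc1 | intermediate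
10 | (R)-epichlorohydrin | ClC[C@H]1CO1 | starting material
11 | 2-lithio-2-{2-[4-(benzyloxy)-3-methoxyphenyl]ethyl}-1,3-dithiane | [Li]C1(CCc2ccc(OCc3ccccc3)c(OC)c2)SCCCS1 | intermediate (not isolated)
12 | lithium (2R)-1-chloro-3-(2-{2-[4-(benzyloxy)-3-methoxyphenyl]ethyl}-1,3-dithian-2-yl)propan-2-olate | COc1cc(CCC2(C[C@@H](O[Li])CCl)SCCCS2)ccc1OCc1ccccc1 | intermediate (not isolated)
13 | 2-{2-[4-(benzyloxy)-3-methoxyphenyl]ethyl}-2-{[(2R)-oxiran-2-yl]methyl}-1,3-dithiane | COc1cc(CCC2(C[C@@H]3CO3)SCCCS2)ccc1OCc1ccccc1 | intermediate (not isolated)
14 | 2-lithio-2-[4-(benzyloxy)-3,5-dimethoxyphenyl]-1,3-dithiane | [Li]C1(c2cc(OC)c(OCc3ccccc3)c(OC)c2)SCCCS1 | intermediate (not isolated)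
15 | (2R)-1-{2-[4-(benzyloxy)-3,5-dimethoxyphenyl]-1,3-dithian-2-yl}-3-(2-{2-[4-(benzyloxy)-3-methoxyphenyl]ethyl}-1,3-dithian-2-yl)propan-2-ol | COc1cc(CCC2(C[C@@H](O)CC3(c4cc(OC)c(OCc5ccccc5)c(OC)c4)SCCCS3)SCCCS2)ccc1OCc1ccccc1 | intermediate
16 | (3R)-1-[4-(benzyloxy)-3,5-dimethoxyphenyl]-7-[4-(benzyloxy)-3-methoxyphenyl]-3-hydroxyheptane-1,5-dione | COc1cc(CCC(=O)C[C@@H](O)CC(=O)c2cc(OC)c(OCc3ccccc3)c(OC)c2)ccc1OCc1ccccc1 | intermediate
17 | (1S,3R,5S)-1-[4-(benzyloxy)-3,5-dimethoxyphenyl]-7-[4-(benzyloxy)-3-methoxyphenyl]heptane-1,3,5-triol | COc1cc(CC[C@H](O)C[C@@H](O)C[C@H](O)c2cc(OC)c(OCc3ccccc3)c(OC)c2)ccc1OCc1ccccc1 | intermediate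
18 | (2S,4R,6S)-2-[4-(benzyloxy)-3,5-dimethoxyphenyl]-6-{2-[4-(benzyloxy)-3-methoxyphenyl]ethyl}oxan-4-ol (all-cis) | COc1cc(CC[C@H]2C[C@@H](O)C[C@@H](c3cc(OC)c(OCc4ccccc4)c(OC)c3)O2)ccc1OCc1ccccc1 | intermediate
19 | (2S,4R,6S)-2-(4-hydroxy-3,5-dimethoxyphenyl)-6-[2-(4-hydroxy-3-methoxyphenyl)ethyl]oxan-4-ol (all-cis) | COc1cc(CC[C@H]2C[C@@H](O)C[C@@H](c3cc(OC)c(O)c(OC)c3)O2)ccc1O | target

## Step count and risks

Total: 11 steps. Longest linear sequence: 9 steps (eugenol 1 to 19: steps 1–4 and 7–11); the syringaldehyde branch (steps 5–6) joins at step 7.

**Step 7 (key step).**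
- Risk: sluggish opening of epoxide 13 by the stabilised benzylic anion 14, so that 13 survives or is consumed by side reactions.
- Risk: erosion of enantiomeric purity if part of 11 displaces chloride directly.
- Risk: competing metalation of the benzyl ether during the t-BuLi lithiation of 6.
- Fallback: the roles of the two anions are exchanged and the other enantiomer of the linchpin is used. Starting from 9, anion 14 (n-BuLi) is added to purchased (S)-epichlorohydrin (ClC[C@@H]1CO1). This gives lithium (2S)-1-chloro-3-{2-[4-(benzyloxy)-3,5-dimethoxyphenyl]-1,3-dithian-2-yl}propan-2-olate F1, which closes on warming to 2-[4-(benzyloxy)-3,5-dimethoxyphenyl]-2-{[(2S)-oxiran-2-yl]methyl}-1,3-dithiane F2. F2 is isolated and its enantiomeric purity checked. The more nucleophilic, non-stabilised anion 11 (from 6) then opens F2. Because both the order and the enantiomer are changed, the same R carbinol results and the route is rejoined at 15.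

**Step 8.**
- Risk: incomplete hydrolysis of the slower dialkyl dithiane, and dehydration or retro-aldol cleavage of the liberated β-hydroxy diketone on prolonged warming.
- Fallback: starting from 15, the carbinol is silylated (TBSOTf, 2,6-lutidine) to the tert-butyldimethylsilyl ether of 15 F3. F3 can be unmasked under more forcing conditions (MeI, CaCO3, aqueous MeCN, 60 °C) to the silyl ether of the diketone F4. Desilylation with HF·pyridine returns to the route at 16.

**Step 9.**
- Risk: incomplete reduction of the electron-rich aryl ketone, which is a poor hydride acceptor.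
- Risk: lower facial selectivity at the dialkyl ketone than the anti relationship requires.
- Fallback: starting from 16, the reduction is held at −40 °C so that only the dialkyl ketone is reduced. This gives (3R,5S)-1-[4-(benzyloxy)-3,5-dimethoxyphenyl]-7-[4-(benzyloxy)-3-methoxyphenyl]-3,5-dihydroxyheptan-1-one F5. F5 is closed by reductive etherification (Et3SiH, BF3·OEt2, CH2Cl2/MeCN, −78 to −40 °C): hemiketal formation, loss of water to the 2-aryl oxocarbenium ion, and axial hydride delivery give the 2,6-cis ring. This bypasses 17 and step 10 and rejoins the route at 18.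

**Step 10.**
- Risk: loss of a proton from the benzylic cation to give a styrene, whose allylic C4 hydroxyl can ionise in turn.
- Risk: reluctant ionisation, because the benzyloxy group lies between two methoxy groups and is twisted out of conjugation.
- Risk: incomplete equilibration to the cis isomer.
- Fallback: the order of ring closure and deprotection is reversed. Starting from 17, hydrogenolysis (H2, Pd/C, EtOAc) gives (1S,3R,5S)-1-(4-hydroxy-3,5-dimethoxyphenyl)-7-(4-hydroxy-3-methoxyphenyl)heptane-1,3,5-triol F6. Under very mild acid (PPTS, MeCN) its free para-hydroxybenzylic carbinol loses water to the para-quinone methide 4-[(3S,5S)-3,5-dihydroxy-7-(4-hydroxy-3-methoxyphenyl)heptylidene]-2,6-dimethoxycyclohexa-2,5-dien-1-one F7. The C2 hydroxyl adds to F7 in a reversible 1,6-addition that should settle on the all-cis ring. The fallback ends directly at 19.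

**Step 11.**
- Risk: over-reduction, namely hydrogenolysis of the benzylic ring C–O bond next to the electron-rich arene, which would open the oxane.
- Fallback: starting from 18, the benzyl groups are removed by Lewis acid with a cation scavenger (BCl3, pentamethylbenzene, CH2Cl2, −78 °C). This gives 19 with no new intermediate. Should the ring C–O bond ionise transiently, reclosure is under the same thermodynamic control as in step 10.

## Further compounds

F1 | step 7 | lithium (2S)-1-chloro-3-{2-[4-(benzyloxy)-3,5-dimethoxyphenyl]-1,3-dithian-2-yl}propan-2-olate | COc1cc(C2(C[C@H](O[Li])CCl)SCCCS2)cc(OC)c1OCc1ccccc1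
F2 | step 7 | 2-[4-(benzyloxy)-3,5-dimethoxyphenyl]-2-{[(2S)-oxiran-2-yl]methyl}-1,3-dithiane | COc1cc(C2(C[C@H]3CO3)SCCCS2)cc(OC)c1OCc1ccccc1
F3 | step 8 | tert-butyldimethylsilyl ether of 15, (R) at the silyloxy carbon | COc1cc(CCC2(C[C@@H](O[Si](C)(C)C(C)(C)C)CC3(c4cc(OC)c(OCc5ccccc5)c(OC)c4)SCCCS3)SCCCS2)ccc1OCc1ccccc1
F4 | step 8 | (3R)-1-[4-(benzyloxy)-3,5-dimethoxyphenyl]-7-[4-(benzyloxy)-3-methoxyphenyl]-3-(tert-butyldimethylsilyloxy)heptane-1,5-dione | COc1cc(CCC(=O)C[C@@H](O[Si](C)(C)C(C)(C)C)CC(=O)c2cc(OC)c(OCc3ccccc3)c(OC)c2)ccc1OCc1ccccc1
F5 | step 9 | (3R,5S)-1-[4-(benzyloxy)-3,5-dimethoxyphenyl]-7-[4-(benzyloxy)-3-methoxyphenyl]-3,5-dihydroxyheptan-1-one | COc1cc(CC[C@H](O)C[C@@H](O)CC(=O)c2cc(OC)c(OCc3ccccc3)c(OC)c2)ccc1OCc1ccccc1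
F6 | step 10 | (1S,3R,5S)-1-(4-hydroxy-3,5-dimethoxyphenyl)-7-(4-hydroxy-3-methoxyphenyl)heptane-1,3,5-triol | COc1cc(CC[C@H](O)C[C@@H](O)C[C@H](O)c2cc(OC)c(O)c(OC)c2)ccc1O
F7 | step 10 | 4-[(3S,5S)-3,5-dihydroxy-7-(4-hydroxy-3-methoxyphenyl)heptylidene]-2,6-dimethoxycyclohexa-2,5-dien-1-one | COC1=CC(=CC[C@H](O)C[C@@H](O)CCc2ccc(O)c(OC)c2)C=C(OC)C1=O
F0 | step 11 | none | none
A1 | alternative 1 | all-cis 2-[(E)-2-(4-benzyloxy-3-methoxyphenyl)ethenyl]-4-(tert-butyldimethylsilyloxy)-6-(3,5-dimethoxy-4-pivaloyloxyphenyl)oxane, ring configured as in 19 | COc1cc(/C=C/[C@H]2C[C@@H](O[Si](C)(C)C(C)(C)C)C[C@@H](c3cc(OC)c(OC(=O)C(C)(C)C)c(OC)c3)O2)ccc1OCc1ccccc1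
A2 | alternative 1 | (E)-1-(4-benzyloxy-3-methoxyphenyl)-5-(tert-butyldimethylsilyloxy)-7-(3,5-dimethoxy-4-pivaloyloxyphenyl)hept-2-ene-1,7-diol, 5,7-anti, C1 unassigned | COc1cc(C(O)/C=C/C[C@@H](O[Si](C)(C)C(C)(C)C)C[C@@H](c2cc(OC)c(OC(=O)C(C)(C)C)c(OC)c2)O)ccc1OCc1ccccc1
A3 | alternative 2 | methyl 2,6-cis-6-[4-(benzyloxy)-3,5-dimethoxyphenyl]-2-{2-[4-(benzyloxy)-3-methoxyphenyl]ethyl}-4-hydroxy-5,6-dihydro-2H-pyran-3-carboxylate | COc1cc(CC[C@H]2C(C(=O)OC)=C(O)C[C@@H](c3cc(OC)c(OCc4ccccc4)c(OC)c3)O2)ccc1OCc1ccccc1
A4 | alternative 2 | 1-methoxy-1,3-bis(trimethylsilyloxy)buta-1,3-diene | COC(O[Si](C)(C)C)=CC(=C)O[Si](C)(C)C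
A5 | alternative 3 | 2,6-cis-2-[4-(benzyloxy)-3,5-dimethoxyphenyl]-6-{2-[4-(benzyloxy)-3-methoxyphenyl]ethyl}oxan-4-one | COc1cc(CC[C@H]2CC(=O)C[C@@H](c3cc(OC)c(OCc4ccccc4)c(OC)c3)O2)ccc1OCc1ccccc1
A6 | alternative 3 | 2,6-cis-6-[4-(benzyloxy)-3,5-dimethoxyphenyl]-2-{2-[4-(benzyloxy)-3-methoxyphenyl]ethyl}-4-methylidene-1,3-dioxane | COc1cc(CC[C@H]2OC(=C)C[C@@H](c3cc(OC)c(OCc4ccccc4)c(OC)c3)O2)ccc1OCc1ccccc1
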